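## The problem

Target 20 is a C2-symmetric 1,4-dioxane with a methyl group on C3 and C5 and an unsymmetrical 2,2'-biphenol arm on C2 and C6. All four ring carbons are stereogenic and (R). Neighbouring substituents are trans (C2-aryl/C3-methyl and C5-methyl/C6-aryl), and the pairs related across each ring oxygen are trans as well. A chair therefore holds one aryl/methyl pair diequatorial and the other diaxial, so the array is not simply the thermodynamic sink and has to be set under kinetic control. C3 and C5 flank O4 and correspond to two lactic acid units joined as an ether. Once fixed, they can direct the creation of C2 and C6; the reverse order offers no comparable handle. O1 joins two benzylic carbons whose aryl groups carry a para oxygen. This dibenzylic ether ionizes under acid (epimerization, ring opening), and as the free phenol it can expel alkoxide to a quinone methide under base and heat. The terminal allyl groups do not tolerate palladium hydrides or arylpalladium species at high temperature, so they should arrive late, and the four phenols must be masked during metal catalysis. The feature that makes the key step possible is this: each biaryl bond joins the carbon ortho to OH on ring A (the ring on the dioxane) to the carbon ortho to OH on ring B (the allyl-bearing ring). Ring A is para-substituted by the dioxane carbon, so its two ortho C–H bonds are equivalent, and one silicon atom can bridge the two phenolic oxygens and hold a halogenated carbon of ring B next to a C–H bond of ring A.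

## Retrosynthesis

**20 from 19.** The four phenols of 20 are masked pairwise as two di-tert-butylsilylene bridges in 19, so the last step cuts only Si–O bonds. The bridge is the tether of the key step and costs no extra protecting-group step. It also keeps the phenols neutral while the allyl groups are put on. The forward reaction is a buffered fluoride cleavage that must leave the allyl groups and the dibenzylic ether alone.

**19 from 17 and 18.** The two aryl–CH2 bonds are cut, which leads to the dichloride 17 and allylboronic acid pinacol ester 18. An allyl group could not be carried through a palladium-catalysed arylation at 110 °C without Heck insertion or double-bond migration. Chlorine on the same carbon is inert to a PPh3-ligated catalyst but is activated by a dialkylbiarylphosphine, so it is orthogonal to the bromine used in the key step. The forward reaction is a twofold Suzuki–Miyaura coupling of electron-rich aryl chlorides.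

**17 from 16.** Both biaryl bonds are cut, each between the ortho carbon of ring A and the bromine-bearing carbon of ring B. The neighbouring options are weaker: an intermolecular Suzuki coupling needs ring A halogenated and ring B borylated, and oxidative phenol coupling cannot distinguish cross- from homocoupling. In 16 the O–Si–O tether makes the cross-coupling intramolecular, and ring A needs no prefunctionalization. The precursor 16 contains no biaryl bond and is assembled from a bisphenol and a simple bromophenol. The forward reaction must insert into C–Br and not C–Cl, arylate only the ortho C–H of ring A, and do so twice in one molecule.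

**16 from 11 and 14.** The two Si–O bonds to ring A are cut, which gives the bisphenol 11 and the hydrosilane 14. The latter is activated in the flask as the bromosilane 15 and comes from 2-bromo-4-chlorophenol 12 and di-tert-butylchlorosilane 13. Activating the silicon on the simple partner keeps electrophilic bromine away from the dioxane. The forward reaction must silylate both phenols completely.

**11 from 7 and 8.** After desilylation of 10 to 11, the C2–aryl and C6–aryl bonds are cut, leading to the bis-acetal 7 and tert-butyldimethyl(phenoxy)silane 8, through the monoaryl acetate 9. This polarity is chosen for its stereochemical outcome: an arene adding to a hydrogen-substituted cyclic oxocarbenium ion enters axially and anti to the adjacent methyl, which is the trans relationship 20 needs. The two neighbouring cuts give less control. Closing O1 last by benzylic ionization, or delivering hydride to an aryl-substituted oxocarbenium ion, would favour an equatorial aryl cis to an axial methyl. The precursor 7 has only the two lactate-derived stereocentres. The forward reaction must be para-selective, twofold and kinetically controlled.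

**7 from 4.** The acetal C–O bonds at O1 are cut. O1 is the hydrate oxygen of the dialdehyde 5, which closes to the bis-hemiacetal 6 and is acetylated to 7; 5 comes from the diester 4 by partial reduction. No C–C bond is made and the methyl centres are untouched. The forward reaction must stop at the aldehyde oxidation level without epimerizing the α-alkoxy centres.

**4 from 2 and 3.** The O4–C bond is cut. Ethyl (R)-lactate 3 serves as the oxygen nucleophile with retention, and the triflate 2 of ethyl (S)-lactate 1 as the electrophile with inversion. This gives the (R,R)-ether with both centres from the chiral pool. The forward reaction is an SN2 displacement that must outrun E2 elimination of the triflate.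

## Roads not taken

**Alternative 1:** The cut is at O1–C2 and O1–C6. In the forward direction, [Ir(cod)Cl]2 with a chiral phosphoramidite would join two molecules of the cinnamyl carbonate A1 and one of water to the bis-branched diallyl ether A2, setting both benzylic centres. Its merit is real: C2 and C6 would be fixed by a catalyst from achiral material, whereas the chosen plan relies on substrate control for these two centres. The weak points lie in what follows and in the step itself. The second etherification must use the hindered secondary allylic alcohol from the first as nucleophile, and the C2-symmetric ether must win over the meso ether. After A2, the O4 bridge and both methyl-bearing centres still have to be made, by a twofold Markovnikov C–O bond formation across two vinyl groups (for example with Hg(OAc)2, then reduction) under 1,2-induction only. The doubly activated allylic benzylic ether is prone to ionization throughout. The biaryl problem is left untouched; the tosylates are only handles for it. Against the catalytic control of C2/C6, the chosen plan sets that C3, C5 and the O4 bridge come intact from lactate, and that C2 and C6 are then set on a ring, leaving one open stereochemical question instead of two.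

**Alternative 2:** The cut is at O4–C3 and C2–C3. In the forward direction, Rh2(OAc)4 would deliver an ethoxycarbonyl carbene to the oxygen next to the methyl-bearing carbon of the dioxolane A3, and a 1,2-shift of the benzylic acetal carbon would expand the ring to the dioxane ester A4. Its merit is that C5 and C6 would come from a reliable asymmetric dihydroxylation and the ring would be assembled in one step from robust building blocks, with no question of arene nucleophilicity. The weak points are several. Two acetal oxygens compete for the carbene. The 1,2-shift of an oxonium ylide passes through a radical pair, so the configuration at the migrating benzylic carbon is eroded. The new centre C3 has no controlling element. The ester then has to be taken down to a methyl group in about three steps next to acid-sensitive benzylic ethers. The carbene can also insert into the acetal C–H bond or add to the electron-rich arenes. The chosen plan has the methyl groups in place from the start and needs no oxidation-state correction on the ring; it gives away only the reagent-controlled setting of C6.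

**Alternative 3:** The cut is at C2–aryl and C6–aryl, as in the chosen plan, but with the biaryl already present in the nucleophile. Me3SiOTf would ionize the diacetate 7 and the silylated bromobiphenol A5 would attack through the carbon para to oxygen of its unbrominated ring, giving the dibromide A6. This road is more convergent than the chosen one and is better in two respects. No palladium-catalysed C–H arylation has to be run twice on the precious dioxane, and the final allylation would act on aryl bromides, which is easier than on chlorides. Its weak points are these. A5 is itself an unsymmetrical 2,2'-biphenol derivative, so the cross-coupling problem is only moved, admittedly to a simpler substrate. A5 must be used in excess in a step whose stereochemical outcome is the main uncertainty of either plan. Its reacting ring carries an ortho aryl group and a twisted, hindered silyl ether, which should lower its nucleophilicity below that of 8. The chosen plan sets against this that the uncertain arylation is done with the simplest and cheapest arene, that its stereochemical result can be secured at the stage of the simple bisphenol 11 before anything valuable is attached, and that the tether then guarantees which phenol couples with which.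

Key step: step 9

Remark on the chemistry: the (R,R)-ether 4 needs one lactate unit with retention and one with inversion, so ethyl (S)-lactate 1 supplies the electrophile and ethyl (R)-lactate 3 the nucleophile. Compounds 6, 7 and 9 are used as anomer mixtures, because the acetal carbons become planar in step 5.

## Route

Step 1
Reactants: 1 ethyl (S)-lactate
Product: 2 ethyl (2S)-2-{[(trifluoromethyl)sulfonyl]oxy}propanoate
Conditions: Tf2O, 2,6-lutidine, CH2Cl2, −78 → 0 °C
Reagents that add atoms: trifluoromethanesulfonic anhydride, O=S(=O)(OS(=O)(=O)C(F)(F)F)C(F)(F)F
Why: O-sulfonylation of a secondary alcohol; no bond to the stereocentre is broken, so the (S) configuration is kept. The adjacent ester disfavours ionization, so the triflate can be isolated and used at once.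

Step 2
Reactants: 3 ethyl (R)-lactate; 2 ethyl (2S)-2-{[(trifluoromethyl)sulfonyl]oxy}propanoate
Product: 4 diethyl (2R,2'R)-2,2'-oxydipropanoate
Conditions: 3, NaH (0.95 equiv), THF, 0 °C; then 2, −78 → 0 °C
Reagents that add atoms: none
Why: Williamson ether synthesis by SN2 displacement of an α-carbonyl triflate: the sodium alkoxide of 3 attacks C2 of 2 with inversion (S to R), while the carbinol centre of 3 is untouched, which gives the (R,R)-ether. A slight deficit of base and low temperature hold back ester enolization and E2 loss of triflate.

Step 3
Reactants: 4 diethyl (2R,2'R)-2,2'-oxydipropanoate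
Product: 6 (3R,5R)-3,5-dimethyl-1,4-dioxane-2,6-diol (anomer mixture), via (2R,2'R)-2,2'-oxydipropanal 5 (not isolated)
Conditions: i-Bu2AlH (2.2 equiv), CH2Cl2, −78 °C; MeOH, then Na2SO4·10H2O, rt, filtration
Reagents that add atoms: water, O
Why: Partial reduction of α-alkoxy esters with i-Bu2AlH stops at the aldehyde level because the chelated aluminium hemiacetal survives at −78 °C until it is hydrolysed. Dialdehyde 5 takes up one water and closes to the six-membered bis-hemiacetal 6, as diglycolaldehyde-type dialdehydes do, which also protects the enolizable α-centres; the methyl centres are not touched.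

Step 4
Reactants: 6 (3R,5R)-3,5-dimethyl-1,4-dioxane-2,6-diol
Product: 7 (3R,5R)-3,5-dimethyl-1,4-dioxane-2,6-diyl diacetate (anomer mixture)
Conditions: Ac2O, pyridine, DMAP (cat.), CH2Cl2, 0 °C → rt
Reagents that add atoms: acetic anhydride, CC(=O)OC(C)=O
Why: Acylation of lactol hydroxyl groups under nucleophilic catalysis traps the cyclic form. The anomer ratio is irrelevant for the next step.

Step 5
Reactants: 7 (3R,5R)-3,5-dimethyl-1,4-dioxane-2,6-diyl diacetate; 8 tert-butyldimethyl(phenoxy)silane
Product: 10 (2R,3R,5R,6R)-2,6-bis{4-[(tert-butyldimethylsilyl)oxy]phenyl}-3,5-dimethyl-1,4-dioxane, via monoaryl acetate 9 (not isolated)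
Conditions: 8 (6 equiv), Me3SiOTf (2.4 equiv), 2,6-di-tert-butyl-4-methylpyridine (2.5 equiv), CH2Cl2, −78 → −40 °C; Et3N, aq. NaHCO3 at −40 °C
Reagents that add atoms: none
Why: Friedel–Crafts C-arylation of lactol acetates, the reaction type used for aryl C-glycosides: Me3SiOTf ionizes each acetate to a cyclic oxocarbenium ion, which the para carbon of 8 attacks (the bulky silyl ether shields the ortho carbons) while the hindered pyridine takes up the acid. Each arene should enter axially on the half-chair from the face opposite the neighbouring methyl, which avoids a developing gauche contact, so C2 is set trans to the C3 methyl; in the second arylation the competing half-chair would put the first aryl syn-axial to the incoming arene, so C6 is likewise set trans to the C5 methyl. With the trans-3,5-dimethyl backbone from lactate this gives the C2-symmetric (2R,3R,5R,6R) isomer, and the low temperature keeps the product from re-ionizing at its benzylic C–O bonds.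

Step 6
Reactants: 10 (2R,3R,5R,6R)-2,6-bis{4-[(tert-butyldimethylsilyl)oxy]phenyl}-3,5-dimethyl-1,4-dioxane
Product: 11 4,4'-[(2R,3R,5R,6R)-3,5-dimethyl-1,4-dioxane-2,6-diyl]diphenol
Conditions: Bu4NF, AcOH, THF, 0 °C
Reagents that add atoms: none
Why: Fluoride cleavage of aryl silyl ethers. The acetic acid buffer keeps the medium near neutral, so the para-hydroxybenzylic ether neither ionizes nor goes to a quinone methide; no stereocentre is involved.

Step 7
Reactants: 12 2-bromo-4-chlorophenol; 13 di-tert-butylchlorosilane
Product: 14 (2-bromo-4-chlorophenoxy)di-tert-butylsilane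
Conditions: imidazole, DMF, rt
Reagents that add atoms: none
Why: Silylation of a phenol with a chlorohydrosilane under imidazole catalysis. The small Si–H substituent lets the di-tert-butylsilyl group reach the ortho-bromophenol oxygen at room temperature.

Step 8
Reactants: 14 (2-bromo-4-chlorophenoxy)di-tert-butylsilane; 11 4,4'-[(2R,3R,5R,6R)-3,5-dimethyl-1,4-dioxane-2,6-diyl]diphenol
Product: 16 (2R,3R,5R,6R)-2,6-bis(4-{[(2-bromo-4-chlorophenoxy)di-tert-butylsilyl]oxy}phenyl)-3,5-dimethyl-1,4-dioxane, via bromosilane 15 (not isolated)
Conditions: 14 (2.4 equiv), N-bromosuccinimide (2.2 equiv), CH2Cl2, 0 °C → rt; then 11 (1 equiv), imidazole, DMF, rt → 40 °C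
Reagents that add atoms: N-bromosuccinimide, O=C1CCC(=O)N1Br (its bromine is in 15 only and is lost again on the way to 16)
Why: Bromodehydrogenation of the hydrosilane gives the Si–Br compound 15, which silylates both phenols of 11 under imidazole catalysis (silyl ether formation) to the unsymmetrical bis(aryloxy)silanes. The hydrosilane is kept in excess over N-bromosuccinimide so that no electrophilic bromine is left when the electron-rich bisphenol is added.

Step 9
Reactants: 16 (2R,3R,5R,6R)-2,6-bis(4-{[(2-bromo-4-chlorophenoxy)di-tert-butylsilyl]oxy}phenyl)-3,5-dimethyl-1,4-dioxane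
Product: 17 (2R,3R,5R,6R)-2,6-bis(6,6-di-tert-butyl-10-chlorodibenzo[d,f][1,3,2]dioxasilepin-2-yl)-3,5-dimethyl-1,4-dioxane
Conditions: Pd(OAc)2 (10 mol %), PPh3 (20 mol %), Cs2CO3 (3 equiv), toluene, 110 °C, argon
Reagents that add atoms: none
Why: Zerovalent palladium, formed from Pd(OAc)2 and PPh3, adds oxidatively to the C–Br bond of ring B in each arm; carbonate replaces bromide on the divalent arylpalladium species and removes the ortho hydrogen of ring A in a concerted metalation–deprotonation to give an eight-membered diarylpalladium palladacycle, and reductive elimination forms the biaryl bond and returns zerovalent palladium. The closest known reaction type is the palladium-catalysed intramolecular C–H arylation of bis(aryloxy)di-tert-butylsilanes to dibenzodioxasilepines, which after fluoride treatment is a route to unsymmetrical 2,2'-biphenols; here it runs twice in one molecule. Each of the two rings closed is a seven-membered 1,3,2-dioxasilepine, closed by aryl–aryl bond formation between two sp2 carbons held together by the O–Si–O bridge, that is by intramolecular direct arylation and not by closure at a tetrahedral centre. No stereocentre is created: the four dioxane centres are remote, carry no hydrogen that carbonate could remove, and the bridged biaryl axis has only oxygen ortho substituents, so no stable atropisomers are expected. Chemoselectivity for C–Br over C–Cl follows from the PPh3-ligated catalyst, which does not insert into electron-rich aryl chlorides at this temperature. Site selectivity follows from the tether: only the two equivalent ortho C–H bonds of ring A can reach palladium, and the para position is occupied by the dioxane carbon. The tert-butyl groups on silicon compress the O–Si–O angle toward the cyclization conformer and shield the Si–O bonds from carbonate.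

Step 10
Reactants: 17 (2R,3R,5R,6R)-2,6-bis(6,6-di-tert-butyl-10-chlorodibenzo[d,f][1,3,2]dioxasilepin-2-yl)-3,5-dimethyl-1,4-dioxane; 18 allylboronic acid pinacol ester
Product: 19 (2R,3R,5R,6R)-2,6-bis(10-allyl-6,6-di-tert-butyldibenzo[d,f][1,3,2]dioxasilepin-2-yl)-3,5-dimethyl-1,4-dioxane
Conditions: 18 (3 equiv), Pd(OAc)2 (5 mol %), SPhos (10 mol %), K3PO4, toluene/H2O (10:1), 80 °C
Reagents that add atoms: none
Why: Suzuki–Miyaura coupling of aryl chlorides with an allylboronate. The electron-rich dialkylbiarylphosphine allows oxidative addition into the electron-rich C–Cl bonds, while the cyclic silylene keeps the phenols neutral; the moderate temperature limits migration of the allyl double bond into conjugation.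

Step 11
Reactants: 19 (2R,3R,5R,6R)-2,6-bis(10-allyl-6,6-di-tert-butyldibenzo[d,f][1,3,2]dioxasilepin-2-yl)-3,5-dimethyl-1,4-dioxane
Product: 20 (2R,3R,5R,6R)-2,6-bis(5'-allyl-2',6-dihydroxy-[1,1'-biphenyl]-3-yl)-3,5-dimethyl-1,4-dioxane
Conditions: Bu4NF (4.4 equiv), AcOH, THF, 0 °C → rt
Reagents that add atoms: none
Why: Fluoride-driven cleavage of the four aryl–O–Si bonds releases the two biphenol units. Buffered, cold conditions leave the allyl groups and the dibenzylic dioxane unchanged, so the four stereocentres set in steps 2 and 5 are carried into the target.

## Compound list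

1 | ethyl (S)-lactate | CCOC(=O)[C@H](C)O | starting material
2 | ethyl (2S)-2-{[(trifluoromethyl)sulfonyl]oxy}propanoate | CCOC(=O)[C@H](C)OS(=O)(=O)C(F)(F)F | intermediate
3 | ethyl (R)-lactate | CCOC(=O)[C@@H](C)O | starting material
4 | diethyl (2R,2'R)-2,2'-oxydipropanoate | CCOC(=O)[C@@H](C)O[C@H](C)C(=O)OCC | intermediate
5 | (2R,2'R)-2,2'-oxydipropanal | O=C[C@@H](C)O[C@H](C)C=O | intermediate
6 | (3R,5R)-3,5-dimethyl-1,4-dioxane-2,6-diol, anomer mixture | OC1OC(O)[C@@H](C)O[C@@H]1C | intermediate
7 | (3R,5R)-3,5-dimethyl-1,4-dioxane-2,6-diyl diacetate, anomer mixture | CC(=O)OC1OC(OC(C)=O)[C@@H](C)O[C@@H]1C | intermediate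
8 | tert-butyldimethyl(phenoxy)silane | CC(C)(C)[Si](C)(C)Oc1ccccc1 | starting material
9 | (3R,5R,6R)-6-{4-[(tert-butyldimethylsilyl)oxy]phenyl}-3,5-dimethyl-1,4-dioxan-2-yl acetate, either configuration at C2 | CC(C)(C)[Si](C)(C)Oc1ccc(cc1)[C@H]1OC(OC(C)=O)[C@@H](C)O[C@@H]1C | intermediate
10 | (2R,3R,5R,6R)-2,6-bis{4-[(tert-butyldimethylsilyl)oxy]phenyl}-3,5-dimethyl-1,4-dioxane | CC(C)(C)[Si](C)(C)Oc1ccc(cc1)[C@H]1O[C@H](c2ccc(O[Si](C)(C)C(C)(C)C)cc2)[C@@H](C)O[C@@H]1C | intermediate
11 | 4,4'-[(2R,3R,5R,6R)-3,5-dimethyl-1,4-dioxane-2,6-diyl]diphenol | Oc1ccc(cc1)[C@H]1O[C@H](c2ccc(O)cc2)[C@@H](C)O[C@@H]1C | intermediate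
12 | 2-bromo-4-chlorophenol | Oc1ccc(Cl)cc1Br | starting material
13 | di-tert-butylchlorosilane | CC(C)(C)[SiH](Cl)C(C)(C)C | starting material
14 | (2-bromo-4-chlorophenoxy)di-tert-butylsilane | CC(C)(C)[SiH](Oc1ccc(Cl)cc1Br)C(C)(C)C | intermediate
15 | bromo(2-bromo-4-chlorophenoxy)di-tert-butylsilane | CC(C)(C)[Si](Br)(Oc1ccc(Cl)cc1Br)C(C)(C)C | intermediate
16 | (2R,3R,5R,6R)-2,6-bis(4-{[(2-bromo-4-chlorophenoxy)di-tert-butylsilyl]oxy}phenyl)-3,5-dimethyl-1,4-dioxane | Clc1ccc(c(Br)c1)O[Si](C(C)(C)C)(C(C)(C)C)Oc1ccc(cc1)[C@H]1O[C@H](c2ccc(O[Si](C(C)(C)C)(C(C)(C)C)Oc3ccc(Cl)cc3Br)cc2)[C@@H](C)O[C@@H]1C | intermediate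
17 | (2R,3R,5R,6R)-2,6-bis(6,6-di-tert-butyl-10-chlorodibenzo[d,f][1,3,2]dioxasilepin-2-yl)-3,5-dimethyl-1,4-dioxane (each arm: ring A and ring B joined ortho to their oxygens, the two oxygens bridged by Si(t-Bu)2, Cl para to the ring B oxygen) | Clc1ccc2O[Si](C(C)(C)C)(C(C)(C)C)Oc3ccc(cc3-c2c1)[C@H]1O[C@H](c2ccc3O[Si](C(C)(C)C)(C(C)(C)C)Oc4ccc(Cl)cc4-c3c2)[C@@H](C)O[C@@H]1C | intermediate
18 | allylboronic acid pinacol ester | C=CCB1OC(C)(C)C(C)(C)O1 | starting material
19 | (2R,3R,5R,6R)-2,6-bis(10-allyl-6,6-di-tert-butyldibenzo[d,f][1,3,2]dioxasilepin-2-yl)-3,5-dimethyl-1,4-dioxane | C=CCc1ccc2O[Si](C(C)(C)C)(C(C)(C)C)Oc3ccc(cc3-c2c1)[C@H]1O[C@H](c2ccc3O[Si](C(C)(C)C)(C(C)(C)C)Oc4ccc(CC=C)cc4-c3c2)[C@@H](C)O[C@@H]1C | intermediate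
20 | (2R,3R,5R,6R)-2,6-bis(5'-allyl-2',6-dihydroxy-[1,1'-biphenyl]-3-yl)-3,5-dimethyl-1,4-dioxane (CID71580863) | C=CCc1ccc(O)c(-c2cc([C@H]3O[C@H](c4ccc(O)c(-c5cc(CC=C)ccc5O)c4)[C@@H](C)O[C@@H]3C)ccc2O)c1 | target

## Step count and risks

Total: 11 steps. Longest linear sequence: 10 steps (steps 1–6 and 8–11); step 7 is a one-step branch.

**Step 9 (key step).** The arylpalladium bromide may be reduced to the debrominated arene before the C–H bond of ring A is cleaved, and the second cyclization may lag behind the first, because two independent eight-membered palladacycles have to form in one molecule. Traces of water at 110 °C could also let carbonate cleave an Si–O bond and free a phenoxide para to the benzylic ether. The fallback sets out from 11 and forms the biaryl bonds by conventional cross-coupling. Ortho-bromination of both phenol rings with N-bromosuccinimide in CH2Cl2 at 0 °C should give (2R,3R,5R,6R)-2,6-bis(3-bromo-4-hydroxyphenyl)-3,5-dimethyl-1,4-dioxane F1. Suzuki–Miyaura coupling with commercial (5-chloro-2-hydroxyphenyl)boronic acid (Pd(PPh3)4, Na2CO3, 1,2-dimethoxyethane/H2O, 80 °C; C–Br reacts, C–Cl does not) should give the bis(chlorobiphenol) (2R,3R,5R,6R)-2,6-bis(5'-chloro-2',6-dihydroxy-[1,1'-biphenyl]-3-yl)-3,5-dimethyl-1,4-dioxane F2. Bridging each biphenol with di-tert-butylsilyl bis(trifluoromethanesulfonate) and 2,6-lutidine comes back to the route at 17.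

**Step 5.** The monooxygenated arene 8 may be too weak a nucleophile for the oxocarbenium ion, so that proton loss to a dioxene or return of acetate competes. Attack through an ortho carbon, or loss of the kinetic trans selectivity through re-ionization of the new benzylic ether, is also possible. The fallback sets out from 7 and replaces the arene by an organometallic aryl donor. Me3SiBr in CH2Cl2 should convert 7 into (3R,5R)-2,6-dibromo-3,5-dimethyl-1,4-dioxane F3, which is used crude. The arylzinc reagent {4-[(tert-butyldimethylsilyl)oxy]phenyl}zinc bromide F4 is made from commercial (4-bromophenoxy)(tert-butyl)dimethylsilane with Mg and then ZnBr2. It should arylate both α-bromo ether carbons in toluene/di-n-butyl ether, as arylzinc reagents do with glycosyl bromides. The para regiochemistry is then fixed by the carbon–zinc bond and the stereochemical argument (axial entry anti to the adjacent methyl) is unchanged. The fallback comes back to the route at 10.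

**Step 3.** Over-reduction of an ester to the primary alcohol, epimerization of the α-alkoxy aldehyde, or loss of the small polar product during isolation are the likely failures, since two esters must each stop at the aldehyde level. The fallback sets out from 4. Full reduction with LiAlH4 in THF should give (2R,2'R)-2,2'-oxybis(propan-1-ol) F5. A twofold Swern oxidation (oxalyl chloride, dimethyl sulfoxide, Et3N, −78 °C) then gives dialdehyde 5 without an aqueous step, and addition of water comes back to the route at 6.

**Step 8.** Silylation may stop after one phenol, or the bromosilane may be hydrolysed or consumed by succinimide before it reaches the second, hindered site. The fallback sets out from 11 and builds the tether from the other side. Excess di-tert-butylsilyl bis(trifluoromethanesulfonate) with 2,6-lutidine in CH2Cl2 at −78 °C should give the bis(silyl triflate) (2R,3R,5R,6R)-2,6-bis[4-({di-tert-butyl[(trifluoromethylsulfonyl)oxy]silyl}oxy)phenyl]-3,5-dimethyl-1,4-dioxane F6. Adding 2-bromo-4-chlorophenol 12 and imidazole comes back to the route at 16.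

**Step 10.** Oxidative addition into the electron-rich C–Cl bonds may be slow, so that protodeboronation of 18 wins, or a palladium hydride may move the allyl double bond into conjugation with the arene. The fallback sets out from 17 and reverses the polarity. Miyaura borylation (bis(pinacolato)diboron, Pd2(dba)3, XPhos, KOAc, dioxane, 100 °C) should give the bis(boronate) (2R,3R,5R,6R)-2,6-bis[6,6-di-tert-butyl-10-(4,4,5,5-tetramethyl-1,3,2-dioxaborolan-2-yl)dibenzo[d,f][1,3,2]dioxasilepin-2-yl]-3,5-dimethyl-1,4-dioxane F7. Coupling with allyl bromide (Pd(PPh3)4, K2CO3, THF/H2O, 50 °C), in which the reactive allyl electrophile adds to palladium first, comes back to the route at 19.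

## Further compounds

F1 | step 9 | (2R,3R,5R,6R)-2,6-bis(3-bromo-4-hydroxyphenyl)-3,5-dimethyl-1,4-dioxane | Oc1ccc(cc1Br)[C@H]1O[C@H](c2ccc(O)c(Br)c2)[C@@H](C)O[C@@H]1C
F2 | step 9 | (2R,3R,5R,6R)-2,6-bis(5'-chloro-2',6-dihydroxy-[1,1'-biphenyl]-3-yl)-3,5-dimethyl-1,4-dioxane | Oc1ccc(Cl)cc1-c1cc(ccc1O)[C@H]1O[C@H](c2ccc(O)c(c2)-c2cc(Cl)ccc2O)[C@@H](C)O[C@@H]1C
F3 | step 5 | (3R,5R)-2,6-dibromo-3,5-dimethyl-1,4-dioxane | BrC1OC(Br)[C@@H](C)O[C@@H]1C
F4 | step 5 | {4-[(tert-butyldimethylsilyl)oxy]phenyl}zinc bromide | CC(C)(C)[Si](C)(C)Oc1ccc([Zn]Br)cc1
F5 | step 3 | (2R,2'R)-2,2'-oxybis(propan-1-ol) | OC[C@@H](C)O[C@H](C)CO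
F6 | step 8 | (2R,3R,5R,6R)-2,6-bis[4-({di-tert-butyl[(trifluoromethylsulfonyl)oxy]silyl}oxy)phenyl]-3,5-dimethyl-1,4-dioxane | FC(F)(F)S(=O)(=O)O[Si](C(C)(C)C)(C(C)(C)C)Oc1ccc(cc1)[C@H]1O[C@H](c2ccc(O[Si](C(C)(C)C)(C(C)(C)C)OS(=O)(=O)C(F)(F)F)cc2)[C@@H](C)O[C@@H]1C
F7 | step 10 | (2R,3R,5R,6R)-2,6-bis[6,6-di-tert-butyl-10-(4,4,5,5-tetramethyl-1,3,2-dioxaborolan-2-yl)dibenzo[d,f][1,3,2]dioxasilepin-2-yl]-3,5-dimethyl-1,4-dioxane | CC1(C)OB(OC1(C)C)c1ccc2O[Si](C(C)(C)C)(C(C)(C)C)Oc3ccc(cc3-c2c1)[C@H]1O[C@H](c2ccc3O[Si](C(C)(C)C)(C(C)(C)C)Oc4ccc(cc4-c3c2)B2OC(C)(C)C(C)(C)O2)[C@@H](C)O[C@@H]1C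
A1 | alternative 1 | methyl (E)-3-[4-(tosyloxy)phenyl]prop-2-en-1-yl carbonate | COC(=O)OC/C=C/c1ccc(OS(=O)(=O)c2ccc(C)cc2)cc1
A2 | alternative 1 | (S,S)-bis{1-[4-(tosyloxy)phenyl]allyl} ether | Cc1ccc(cc1)S(=O)(=O)Oc1ccc(cc1)[C@H](C=C)O[C@H](c1ccc(OS(=O)(=O)c2ccc(C)cc2)cc1)C=C
A3 | alternative 2 | (4R,5R)-5-methyl-2,4-bis{4-[(triisopropylsilyl)oxy]phenyl}-1,3-dioxolane, either configuration at C2 | CC(C)[Si](C(C)C)(C(C)C)Oc1ccc(cc1)C1O[C@H](c2ccc(O[Si](C(C)C)(C(C)C)C(C)C)cc2)[C@@H](C)O1
A4 | alternative 2 | ethyl (2S,3R,5R,6R)-5-methyl-3,6-bis{4-[(triisopropylsilyl)oxy]phenyl}-1,4-dioxane-2-carboxylate | CC(C)[Si](C(C)C)(C(C)C)Oc1ccc(cc1)[C@H]1O[C@H](c2ccc(O[Si](C(C)C)(C(C)C)C(C)C)cc2)[C@@H](C)O[C@@H]1C(=O)OCC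
A5 | alternative 3 | [(5-bromo-[1,1'-biphenyl]-2,2'-diyl)bis(oxy)]bis(tert-butyldimethylsilane) | CC(C)(C)[Si](C)(C)Oc1ccccc1-c1cc(Br)ccc1O[Si](C)(C)C(C)(C)C
A6 | alternative 3 | (2R,3R,5R,6R)-2,6-bis{5'-bromo-2',6-bis[(tert-butyldimethylsilyl)oxy]-[1,1'-biphenyl]-3-yl}-3,5-dimethyl-1,4-dioxane | Brc1ccc(O[Si](C)(C)C(C)(C)C)c(c1)-c1cc(ccc1O[Si](C)(C)C(C)(C)C)[C@H]1O[C@H](c2ccc(O[Si](C)(C)C(C)(C)C)c(c2)-c2cc(Br)ccc2O[Si](C)(C)C(C)(C)C)[C@@H](C)O[C@@H]1C
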